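## Analysis of the target

The target is a B-type proanthocyanidin dimer, epiafzelechin-(4β→8)-epigallocatechin. An upper flavan-3-ol (rings A and C, with the 4-hydroxyphenyl ring B on C2) is bonded from C4 of ring C to C8 of ring D of a lower flavan-3-ol (rings D and F, with the pyrogallol ring E). There are five stereocentres. C2, C3 and C4 of ring C are all R (2,3-cis, 3,4-trans, so the aryl groups on C2 and C4 are trans). C2 and C3 of ring F are both R (2,3-cis). The lower unit is (−)-epigallocatechin itself, a commercial compound, whereas epiafzelechin is not a bulk chemical, so ring C with its three contiguous stereocentres has to be built. The 2,3-cis relationship in ring C is the classical difficulty of the epi series, because additions and cyclisations steered by the C2 aryl group normally give the 2,3-trans isomer. The product has ten free hydroxyl groups, an oxidation-prone ring E, C2 centres that epimerise in base once the phenols are free, and a C4–C8 bond that ionises in acid; the coupling must also choose C8 over C6 of ring D and stop at the dimer. The feature the route exploits is that C4 of ring C sits on C4a of ring A, whose three oxygen atoms (O1 on C8a, and the oxygens on C5 and C7) stabilise a positive charge at C4. A C3=C4 double bond in ring C is therefore a trioxygenated styrene that should accept a proton at C3. This allows the C3–H bond, the C3 and C4 stereocentres and the C4–C8 bond to ring D to be made in one operation from a flat flav-3-en-3-yl ester, the ester of the flav-3-en-3-ol that is presumed to be the biosynthetic source of 2,3-cis extension units.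

## Retrosynthetic reasoning

**Target 11 to octabenzyl ether 10.** All eight phenols are masked as benzyl ethers, and the two secondary 3-hydroxyl groups are left free. The eight O–CH2Ph bonds are cut last by neutral hydrogenolysis, which avoids both acid (interflavan bond) and base (C2 epimerisation, oxidation of ring E).

**Octabenzyl ether 10 to formate 9, then to enol formate 6 and nucleophile 8.** The cut goes through two bonds of ring C at once: C4–C8 (ring C to ring D) and C3–H. This takes the upper unit back to the flat (2R)-flav-3-en-3-yl formate 6, which has only the C2 stereocentre, and the lower unit back to pentabenzyl epigallocatechin 8. The forward reaction must add a proton to C3 anti to ring B (giving 2,3-cis) and then bond C4 to C8 of 8 anti to the 3-formyloxy group (giving 3,4-trans). Cutting here rather than at C4–C8 alone means that no preformed 2,3-cis flavan-3-ol and no separate C4 activation are needed. The formate in 9 is cut back to the free alcohol of 10 in the same flask.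

**Enol formate 6 to enal 5.** The C3–O bond is traced to a C3–CHO bond: the formyl group of the chromene-3-carbaldehyde 5 is a latent oxygen that a peracid converts into the enol formate by alkenyl migration. This places the oxygen on C3 without touching C2.

**Enal 5 to salicylaldehyde 2 and cinnamaldehyde 4.** Ring C is opened at O1–C2 and C3=C4. Forward, an iminium–enamine domino reaction (oxa-Michael addition, then aldol condensation) closes ring C and sets C2 under control of a chiral secondary amine. This is the only catalyst-controlled stereocentre of the route.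

**Building blocks.** Nucleophile 8 comes from commercial (−)-epigallocatechin 7 by phenol-selective benzylation. Salicylaldehyde 2 comes from 2,4,6-trihydroxybenzaldehyde 1 by twofold benzylation. Cinnamaldehyde 4 comes from 4-(benzyloxy)benzaldehyde 3 by two-carbon homologation.

## Alternatives that were turned down

**Alternative 1:** the textbook disconnection, C4–C8 only, between two preformed protected flavan-3-ols. Tri-O-benzylepiafzelechin A1 would be oxidised at C4 to the 4β-(2-ethoxyethoxy) ether A2, and A2 would be coupled with 8 under a silyl triflate to give 10. The coupling itself is reliable, but it creates only the C4 stereocentre. A1 is not available in quantity and would have to be built from a cinnamyl alcohol and a phloroglucinol ether by Friedel–Crafts alkylation, asymmetric dihydroxylation, cyclisation to the 2,3-trans flavan, and inversion at C3 by oxidation and hydride reduction. That is roughly eight operations before the C4 activation, so the route to the precursor costs more than the key step gains.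

**Alternative 2:** dearomatisation of a flat pelargonidin-type cation. The 3-acetoxyflavylium salt A3 would be attacked at C4 by C8 of 8 to give the 4-aryl-flav-2-ene A4, and the C2=C3 bond would then be hydrogenated. The precursor is very simple, but hydrogen adds to the face away from the pseudoaxial C4 aryl group. H2 and H3 then end up anti to that aryl group, which gives the all-cis (2,3-cis-3,4-cis, 4α) isomer and not the 3,4-trans target. In addition, C4 would be set on a flat cation under only remote control by the stereocentres of 8. A hydride-first variant (hydride at C2, then protonation and arylation) would need C2-over-C4 regioselectivity and enantiofacial control on the same flat cation, two selectivities without support, since dihydropyridine-type donors favour C4.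

**Alternative 3:** annulation of ring C onto the lower unit (disconnection of C4–C4a and O1–C2). The 8-cinnamoyl-type enone A5 would take up a phloroglucinol dibenzyl ether by Friedel–Crafts addition at the β-carbon, and cyclodehydration would give the 2,4-diaryl-4H-chromene A6, which would be hydroborated and oxidised to install the 3-hydroxyl group. C4 would be formed by addition to an acyclic enone with no nearby stereocontrol. Hydroboration adds H (to C2) and boron (to C3) syn and anti to the C4 aryl group, which gives 2,3-trans-3,4-trans. Formylation of 8 at C8 rather than C6 and the olefination add further steps.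

Key step: step 6

Assumption: commercial (−)-epigallocatechin is taken as the enantiopure (2R,3R) compound, so the lower-unit stereocentres are bought and only C2, C3 and C4 of ring C are created.

## Route

Step 1
Reactants: 1 2,4,6-trihydroxybenzaldehyde
Product: 2 2,4-bis(benzyloxy)-6-hydroxybenzaldehyde
Conditions: BnBr (2.05 equiv), K2CO3 (2.2 equiv), DMF, 0 °C to rt
Reagents that add atoms: benzyl bromide, BrCc1ccccc1
Why: Williamson etherification; the hydroxyl group that stays hydrogen-bonded to the formyl group is the least reactive, so two equivalents should stop at the 2,4-diether with one ortho hydroxyl left for ring closure.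

Step 2
Reactants: 3 4-(benzyloxy)benzaldehyde
Product: 4 (E)-3-[4-(benzyloxy)phenyl]prop-2-enal
Conditions: Ph3P=CHCHO (1.1 equiv), toluene, 80 °C
Reagents that add atoms: (triphenylphosphoranylidene)acetaldehyde, O=CC=P(c1ccccc1)(c1ccccc1)c1ccccc1
Why: Wittig olefination with a stabilised ylide should give the E-enal by two-carbon homologation.

Step 3
Reactants: 2 2,4-bis(benzyloxy)-6-hydroxybenzaldehyde; 4 (E)-3-[4-(benzyloxy)phenyl]prop-2-enal
Product: 5 (2R)-5,7-bis(benzyloxy)-2-[4-(benzyloxy)phenyl]-2H-chromene-3-carbaldehyde
Conditions: (S)-α,α-diphenylprolinol trimethylsilyl ether (20 mol %), 2-nitrobenzoic acid (20 mol %), toluene, 4 Å molecular sieves, rt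
Reagents that add atoms: none
Why: Organocatalytic domino oxa-Michael addition/aldol condensation of a salicylaldehyde with a cinnamaldehyde; the phenol should add to the β-carbon of the E-iminium ion on the face away from the diphenyl(silyloxy)methyl group, which sets C2 as R, and the enamine then closes ring C on the formyl group of 2 with loss of water.

Step 4
Reactants: 5 (2R)-5,7-bis(benzyloxy)-2-[4-(benzyloxy)phenyl]-2H-chromene-3-carbaldehyde
Product: 6 (2R)-5,7-bis(benzyloxy)-2-[4-(benzyloxy)phenyl]-2H-chromen-3-yl formate
Conditions: mCPBA (1.05 equiv), CH2Cl2, −20 to 0 °C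
Reagents that add atoms: 3-chloroperbenzoic acid, OOC(=O)c1cccc(Cl)c1
Why: Baeyer–Villiger oxidation of an α-substituted cinnamaldehyde, in which the electron-rich alkenyl group migrates in the Criegee adduct to give the enol formate; the push–pull C3=C4 bond of 5 is a poor partner for epoxidation and C2 is not touched.

Step 5
Reactants: 7 (−)-epigallocatechin
Product: 8 (2R,3R)-5,7-bis(benzyloxy)-2-[3,4,5-tris(benzyloxy)phenyl]chroman-3-ol (5,7,3',4',5'-penta-O-benzylepigallocatechin)
Conditions: BnBr (5.5 equiv), K2CO3 (6 equiv), DMF, 0 °C to rt, argon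
Reagents that add atoms: benzyl bromide, BrCc1ccccc1
Why: Phenol-selective Williamson etherification; the carbonate deprotonates only the five phenols, so the secondary 3-hydroxyl group and both stereocentres should stay as they are.

Step 6
Reactants: 6 (2R)-5,7-bis(benzyloxy)-2-[4-(benzyloxy)phenyl]-2H-chromen-3-yl formate; 8 5,7,3',4',5'-penta-O-benzylepigallocatechin
Product: 10 5,7,4'-tri-O-benzylepiafzelechin-(4β→8)-5,7,3',4',5'-penta-O-benzylepigallocatechin (upper unit 2R,3R,4R; lower unit 2R,3R; both 3-hydroxyl groups free), via formate ester dimer 9 (not isolated)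
Conditions: 8 (4 equiv), HNTf2 (10 mol %), CH2Cl2, −78 to −40 °C, slow addition of 6; then K2CO3, MeOH/THF, 0 °C
Reagents that add atoms: none
Why: Proposed new method: the C3=C4 bond of 6 is both an enol formate and a 2,4,6-trioxygenated styrene, and because O1 and the 5- and 7-benzyloxy groups of ring A stabilise a cation at C4 far better than the formyloxy group stabilises one at C3, the strong acid should protonate C3 and give the same 3-acyloxy C4 cation that Lewis acids generate from 4-alkoxy-3-acyloxyflavans; the closest known reaction types are the Brønsted-acid Markovnikov hydroarylation of electron-rich styrenes and the Friedel–Crafts coupling of C4-activated flavan-3-ol esters with flavan-3-ol nucleophiles. The proton should reach C3 on the face opposite the C2 aryl group, which allylic strain with the 3-formyloxy group holds pseudoaxial, so the formyloxy group ends up cis to ring B and C3 is set as R. The formyloxy group, now axial, bridges to C4 as a 1,3-dioxolan-2-ylium ion or simply shields that face, so C8 of ring D should attack C4 anti to it and set C4 as R (3,4-trans, 4β), as is known for 2,3-cis C4 cations. No ring is closed; the step forms the C3–H and C4–C8 bonds and turns a flat enol ester into the full C2–C3–C4 triad by relay from the single stereocentre C2. The selectivities needed are protonation at C3 rather than C4 (secured by ring A), protonation anti to ring B (secured by the pseudoaxial aryl group, low temperature and fast trapping by excess 8), attack through C8 rather than C6 (the known preference of 5,7-di-O-benzyl flavan-3-ols) and no oligomerisation (excess 8, slow addition of 6). The acid is regenerated when the arenium ion loses its proton, and methanolic K2CO3 then cleaves the formate 9 to 10.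

Step 7
Reactants: 10 5,7,4'-tri-O-benzylepiafzelechin-(4β→8)-5,7,3',4',5'-penta-O-benzylepigallocatechin
Product: 11 epiafzelechin-(4β→8)-epigallocatechin (CNP0290824.1)
Conditions: H2 (1 atm), Pd(OH)2/C, THF/MeOH/H2O, rt; filtration under argon, lyophilisation
Reagents that add atoms: none
Why: Hydrogenolysis of the eight benzyl ethers under neutral conditions should leave the five stereocentres and the acid-labile C4–C8 bond untouched.

## Compound list

1 | 2,4,6-trihydroxybenzaldehyde | O=Cc1c(O)cc(O)cc1O | starting material
2 | 2,4-bis(benzyloxy)-6-hydroxybenzaldehyde | O=Cc1c(O)cc(OCc2ccccc2)cc1OCc1ccccc1 | intermediate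
3 | 4-(benzyloxy)benzaldehyde | O=Cc1ccc(OCc2ccccc2)cc1 | starting material
4 | (E)-3-[4-(benzyloxy)phenyl]prop-2-enal | O=C/C=C/c1ccc(OCc2ccccc2)cc1 | intermediate
5 | (2R)-5,7-bis(benzyloxy)-2-[4-(benzyloxy)phenyl]-2H-chromene-3-carbaldehyde | O=CC1=Cc2c(OCc3ccccc3)cc(OCc3ccccc3)cc2O[C@@H]1c1ccc(OCc2ccccc2)cc1 | intermediate
6 | (2R)-5,7-bis(benzyloxy)-2-[4-(benzyloxy)phenyl]-2H-chromen-3-yl formate | O=COC1=Cc2c(OCc3ccccc3)cc(OCc3ccccc3)cc2O[C@@H]1c1ccc(OCc2ccccc2)cc1 | intermediate
7 | (−)-epigallocatechin, (2R,3R)-2-(3,4,5-trihydroxyphenyl)chromane-3,5,7-triol | Oc1cc(O)c2c(c1)O[C@H](c1cc(O)c(O)c(O)c1)[C@H](O)C2 | starting material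
8 | 5,7,3',4',5'-penta-O-benzylepigallocatechin, (2R,3R)-5,7-bis(benzyloxy)-2-[3,4,5-tris(benzyloxy)phenyl]chroman-3-ol | c1ccccc1COc1cc(OCc3ccccc3)c2c(c1)O[C@H](c1cc(OCc3ccccc3)c(OCc3ccccc3)c(OCc3ccccc3)c1)[C@H](O)C2 | intermediate
9 | 3-O-formyl-5,7,4'-tri-O-benzylepiafzelechin-(4β→8)-5,7,3',4',5'-penta-O-benzylepigallocatechin (upper unit 2R,3R,4R; lower unit 2R,3R) | c1ccccc1COc1ccc([C@H]2Oc3cc(OCc5ccccc5)cc(OCc5ccccc5)c3[C@H](c3c(OCc5ccccc5)cc(OCc5ccccc5)c4c3O[C@H](c3cc(OCc5ccccc5)c(OCc5ccccc5)c(OCc5ccccc5)c3)[C@H](O)C4)[C@H]2OC=O)cc1 | intermediate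
10 | 5,7,4'-tri-O-benzylepiafzelechin-(4β→8)-5,7,3',4',5'-penta-O-benzylepigallocatechin (upper unit 2R,3R,4R; lower unit 2R,3R) | c1ccccc1COc1ccc([C@H]2Oc3cc(OCc5ccccc5)cc(OCc5ccccc5)c3[C@H](c3c(OCc5ccccc5)cc(OCc5ccccc5)c4c3O[C@H](c3cc(OCc5ccccc5)c(OCc5ccccc5)c(OCc5ccccc5)c3)[C@H](O)C4)[C@H]2O)cc1 | intermediate
11 | epiafzelechin-(4β→8)-epigallocatechin (CNP0290824.1; upper unit 2R,3R,4R; lower unit 2R,3R) | Oc1ccc([C@H]2Oc3cc(O)cc(O)c3[C@H](c3c(O)cc(O)c4c3O[C@H](c3cc(O)c(O)c(O)c3)[C@H](O)C4)[C@H]2O)cc1 | target

## Step count and least certain steps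

Total: 7 steps. Longest linear sequence: 5 steps (steps 1, 3, 4, 6, 7).

**Step 6 (key step, proposed new method).** Four things are most likely to go wrong:
- protonation at C4 or acid-catalysed formyl transfer to the free 3-hydroxyl group of 8, which would destroy the enol ester;
- loss of facial selectivity at C3 if protonation becomes reversible before the cation is trapped;
- racemisation at C2 through acid-induced opening of the O1–C2 bond;
- attack of a second cation on the product, leading to oligomers.

Fallback with known chemistry, from 6 back to 9: hydrogenation of the C3=C4 bond of 6 with H2 and [Ir(cod)(PCy3)(py)]PF6 in CH2Cl2, on the face away from ring B, should give the 2,3-cis ester (2R,3R)-5,7-bis(benzyloxy)-2-[4-(benzyloxy)phenyl]chroman-3-yl formate F1. Benzylic oxidation at C4 with DDQ in the presence of 2-ethoxyethanol should give the 4β-ether (2R,3R,4S)-5,7-bis(benzyloxy)-2-[4-(benzyloxy)phenyl]-4-(2-ethoxyethoxy)chroman-3-yl formate F2. Friedel–Crafts coupling of F2 with excess 8 under TMSOTf at −78 °C should give 9, which is methanolysed to 10 as in step 6.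

**Step 4.** The electron-rich enol formate that forms may be epoxidised by the peracid, and the enol ester may hydrolyse on work-up. Fallback that avoids the oxidation of the aldehyde, from 5 back to 10:
- decarbonylation of 5 with RhCl(PPh3)3 in toluene at 80 °C (Tsuji–Wilkinson decarbonylation) should give the flav-3-ene (2S)-5,7-bis(benzyloxy)-2-[4-(benzyloxy)phenyl]-2H-chromene F3, in which C2 keeps its spatial arrangement and only the descriptor changes;
- N-bromosuccinimide in aqueous THF should give the bromohydrin 5,7-bis(benzyloxy)-2-[4-(benzyloxy)phenyl]-3-bromochroman-4-ol F4, with bromine on C3 anti to ring B and the hydroxyl on C4 anti to bromine;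
- K2CO3 in MeOH should close it to the epoxide 5,7-bis(benzyloxy)-2-[4-(benzyloxy)phenyl]-3,4-epoxychromane F5, with the oxygen cis to ring B;
- opening of F5 at C4 by C8 of 8 (excess, BF3·OEt2, CH2Cl2, −78 °C), anti to the epoxide oxygen, should give 10 directly.

**Step 3.** The hydrogen-bonded, donor-substituted formyl group of 2 may close ring C slowly, and reversible oxa-Michael addition at the 4-alkoxybenzylic carbon may erode the enantiomeric purity. Fallback with a different activation, from 2 and 4 back to 5: K2CO3 in 1,4-dioxane at reflux (phenoxide oxa-Michael addition and aldol condensation) should give racemic 5,7-bis(benzyloxy)-2-[4-(benzyloxy)phenyl]-2H-chromene-3-carbaldehyde F6. Preparative chromatography on a chiral stationary phase would then separate 5 from its enantiomer (2S)-5,7-bis(benzyloxy)-2-[4-(benzyloxy)phenyl]-2H-chromene-3-carbaldehyde F7.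

**Step 7.** Debenzylation of the crowded tris(benzyloxy)phenyl ring E may be incomplete, and the free pyrogallol may oxidise in air during isolation. Fallback that changes the isolation, from 10 back to 11: hydrogenolysis as in step 7, then Ac2O/pyridine in the same flask without exposure to air, should give the deca-O-acetate of epiafzelechin-(4β→8)-epigallocatechin F8, which can be purified on silica. Deacetylation with K2CO3 in degassed MeOH at 0 °C under argon, followed by neutralisation with an acidic ion-exchange resin, should give 11.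

## Further compounds

F1 | step 6 | (2R,3R)-5,7-bis(benzyloxy)-2-[4-(benzyloxy)phenyl]chroman-3-yl formate | O=CO[C@@H]1Cc2c(OCc3ccccc3)cc(OCc3ccccc3)cc2O[C@@H]1c1ccc(OCc2ccccc2)cc1
F2 | step 6 | (2R,3R,4S)-5,7-bis(benzyloxy)-2-[4-(benzyloxy)phenyl]-4-(2-ethoxyethoxy)chroman-3-yl formate | c1ccccc1COc1ccc([C@H]2Oc3cc(OCc4ccccc4)cc(OCc4ccccc4)c3[C@H](OCCOCC)[C@H]2OC=O)cc1
F3 | step 4 | (2S)-5,7-bis(benzyloxy)-2-[4-(benzyloxy)phenyl]-2H-chromene | C1=Cc2c(OCc3ccccc3)cc(OCc3ccccc3)cc2O[C@@H]1c1ccc(OCc2ccccc2)cc1
F4 | step 4 | 5,7-bis(benzyloxy)-2-[4-(benzyloxy)phenyl]-3-bromochroman-4-ol (Br anti to ring B, 4-OH anti to Br) | c1ccccc1COc1ccc([C@H]2Oc3cc(OCc4ccccc4)cc(OCc4ccccc4)c3[C@@H](O)[C@@H]2Br)cc1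
F5 | step 4 | 5,7-bis(benzyloxy)-2-[4-(benzyloxy)phenyl]-3,4-epoxychromane (epoxide oxygen cis to ring B) | c1ccccc1COc1ccc([C@H]2Oc3cc(OCc4ccccc4)cc(OCc4ccccc4)c3[C@H]5O[C@H]52)cc1
F6 | step 3 | racemic 5,7-bis(benzyloxy)-2-[4-(benzyloxy)phenyl]-2H-chromene-3-carbaldehyde | O=CC1=Cc2c(OCc3ccccc3)cc(OCc3ccccc3)cc2OC1c1ccc(OCc2ccccc2)cc1
F7 | step 3 | (2S)-5,7-bis(benzyloxy)-2-[4-(benzyloxy)phenyl]-2H-chromene-3-carbaldehyde | O=CC1=Cc2c(OCc3ccccc3)cc(OCc3ccccc3)cc2O[C@H]1c1ccc(OCc2ccccc2)cc1
F8 | step 7 | deca-O-acetate of epiafzelechin-(4β→8)-epigallocatechin | CC(=O)Oc1ccc([C@H]2Oc3cc(OC(C)=O)cc(OC(C)=O)c3[C@H](c3c(OC(C)=O)cc(OC(C)=O)c4c3O[C@H](c3cc(OC(C)=O)c(OC(C)=O)c(OC(C)=O)c3)[C@H](OC(C)=O)C4)[C@H]2OC(C)=O)cc1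
A1 | alternative 1 | 5,7,4'-tri-O-benzylepiafzelechin, (2R,3R)-5,7-bis(benzyloxy)-2-[4-(benzyloxy)phenyl]chroman-3-ol | O[C@@H]1Cc2c(OCc3ccccc3)cc(OCc3ccccc3)cc2O[C@@H]1c1ccc(OCc2ccccc2)cc1
A2 | alternative 1 | (2R,3R,4S)-5,7-bis(benzyloxy)-2-[4-(benzyloxy)phenyl]-4-(2-ethoxyethoxy)chroman-3-ol | c1ccccc1COc1ccc([C@H]2Oc3cc(OCc4ccccc4)cc(OCc4ccccc4)c3[C@H](OCCOCC)[C@H]2O)cc1
A3 | alternative 2 | 3-acetoxy-5,7-bis(benzyloxy)-2-[4-(benzyloxy)phenyl]chromenylium chloride | CC(=O)Oc1cc2c(OCc3ccccc3)cc(OCc3ccccc3)cc2[o+]c1-c1ccc(OCc2ccccc2)cc1.[Cl-]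
A4 | alternative 2 | 3-acetoxy-5,7-bis(benzyloxy)-2-[4-(benzyloxy)phenyl]-4-[penta-O-benzylepigallocatechin-8-yl]-4H-chromene (C4 configuration not controlled) | CC(=O)OC1=C(c2ccc(OCc3ccccc3)cc2)Oc2cc(OCc3ccccc3)cc(OCc3ccccc3)c2C1c1c(OCc2ccccc2)cc(OCc2ccccc2)c2c1O[C@H](c1cc(OCc3ccccc3)c(OCc3ccccc3)c(OCc3ccccc3)c1)[C@H](O)C2
A5 | alternative 3 | (E)-3-[(2R,3R)-5,7-bis(benzyloxy)-3-hydroxy-2-[3,4,5-tris(benzyloxy)phenyl]chroman-8-yl]-1-[4-(benzyloxy)phenyl]prop-2-en-1-one | O=C(/C=C/c1c(OCc2ccccc2)cc(OCc2ccccc2)c2c1O[C@H](c1cc(OCc3ccccc3)c(OCc3ccccc3)c(OCc3ccccc3)c1)[C@H](O)C2)c1ccc(OCc2ccccc2)cc1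
A6 | alternative 3 | 5,7-bis(benzyloxy)-2-[4-(benzyloxy)phenyl]-4-[penta-O-benzylepigallocatechin-8-yl]-4H-chromene (C4 configuration not controlled) | C1(c2ccc(OCc3ccccc3)cc2)=CC(c2c(OCc3ccccc3)cc(OCc3ccccc3)c3c2O[C@H](c2cc(OCc4ccccc4)c(OCc4ccccc4)c(OCc4ccccc4)c2)[C@H](O)C3)c2c(OCc3ccccc3)cc(OCc3ccccc3)cc2O1
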